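The data are calculated for substances that don't exist, noise included.

- Two questions stood on the autumn flask, and one quantity served both.

| flask | substrate | remark | time |
|---|---|---|---|
| autumn | 0.40 M | the very flask that is asked about, followed so far |  |
| midnight | 0.80 M | run made earlier |  |
| flask | 0.40 M |  | 40 h |

| run | time / h | over-reaction product / % | open dimer / % | ring / % | substrate / % |
|---|---|---|---|---|---|
| autumn | 0.667 | 0.4 | 12.3 | 6.3 | 83.3 |
| autumn | 1.33 | 0 | 18.3 | 9.7 | 72.6 |
| autumn | 3.00 | 1.1 | 30.9 | 16.2 | 50.7 |
| autumn | 8.00 | 2.1 | 43.6 | 27.7 | 24.9 |
| midnight | 3.00 | 1.0 | 47.0 | 12.6 | 36.4 |
| midnight | 8.00 | 0.5 | 62.0 | 23.0 | 15.8 |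
| midnight | 15.0 | 4.5 | 63.9 | 26.3 | 6.9 |
| midnight | 40.0 | 12.6 | 64.9 | 21.2 | 2.1 |

(scatter of a reading: 1 percentage point)

1. the species in which most of what was charged as substrate, at 40 h sits (ring / open dimer / substrate / over-reaction product)
2. the largest share itself, whichever of these holds it, in percent of the substrate charged

- percent here means substrate units held: one open dimer counts as two
- the analysis behind the earlier runs scatters by 1 percentage point, standard deviation

- I read the ring side, meaning ring plus over-reaction product, against open dimer at 3.00 h: the ratio was 0.560 in the autumn run and 0.289 in the midnight run, so it was larger at the lower charge.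
- I took the ratio of the two routes to be a fixed concentration over the substrate concentration, so each ratio times the mean substrate concentration of its stretch gave 0.169 M and 0.158 M.
- Their mean, 0.163 M, was my zero of the scale: the equal-split concentration, the substrate concentration at which ring formation and dimer formation use substrate equally, a selectivity factor written as a concentration.
- I began on paper with the dimer step by itself, which turned the whole charge into open dimer.
- Adding the ring step and summing the split until the substrate was used up, with x the equal-split concentration over the charge, gave a dimer share of 1 − x·ln(1 + 1/x).
- For the autumn flask that was 49.4%; for the midnight run it was 63.8%, against a reading of 64.9% at 40.0 h, when that run still showed 2.1% substrate.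
- Last came the product step: from 15.0 h to 40.0 h in the midnight run, open dimer went from 63.9% to 64.9% while ring fell from 26.3% to 21.2%, so I let product draw on ring.
- Ring kept 62.7% of the midnight ring side, which left the autumn flask about 31.7% ring, so I expected open dimer to lead.
- The forecast said open dimer at 50%, and its grounds for the autumn flask after 8.00 h were these: “Dimer gains about 6 points, reaching about 50%”; my share was lower.

    substrate → ring (k = 0.0780 h⁻¹)
    2 substrate → open dimer (k = 0.250 M⁻¹ h⁻¹)
    ring → over-reaction product (k = 0.0160 h⁻¹)

- At 40.0 h the autumn flask held 50.4% open dimer, 29.3% ring, 19.0% over-reaction product and 1.28% substrate, so the largest share, open dimer, stood 0.97 percentage points above my reckoning. The same reckoning on a neighbouring flask charged with 0.16 M, close to the equal-split concentration, gave 30.3% open dimer and about 43.7% ring. That flask held 31.2% open dimer and 25.4% over-reaction product at 40.0 h, and its largest share was ring, at 41.2%.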